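**Assumption:** the target has no stereocentre and no stereogenic axis (all diaryl ether bonds rotate freely), so it is achiral and is made as drawn. The sp3 centres in 16, 19 and 20 (racemic or diastereomer mixtures) vanish on aromatisation.

**Notation:** Bn = benzyl, All = allyl; ring letters A–G follow the target SMILES from left to right.
- A = 2,4,6-tris(benzyloxy)phenyl.
- B, D, F, G = 2,6-bis(benzyloxy)-1,4-phenylene. C-4 carries the oxygen from the ring on its left; C-1 (between the two OBn) carries the oxygen to the next ring or the end group given in brackets.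
- C, E = 3,4,5-tris(benzyloxy)-1,2-phenylene. C-1 carries the oxygen from the left ring; C-2 (next to the 3-OBn) carries the oxygen to the next ring or the end group in brackets.

## Retrosynthetic overview

1. 40 ⇐ 39 by hydrogenolysis of 17 benzyl ethers.
2. 39 ⇐ phenol 26 (rings A–B), extended left to right by five Cu-catalysed aryl ether couplings: iodide 8 supplies rings C and E (allyl-masked OH), bromo-aldehyde 2 supplies rings D, F and G (CHO = masked OH, released by Dakin oxidation).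
3. 26 ⇐ ring A built de novo on the B-ring oxygen: the C–C bond between aryloxymalonyl unit 16/19 and the Mg enolate 18 of dimethyl 3-oxoglutarate is made by a crossed Claisen condensation, then Dieckmann aromatisation (20 → 21), decarboxylation and benzylation.
4. Blocks 2, 8 and 13 ⇐ 4-bromo-2,6-difluorobenzaldehyde, 2,3,4-trihydroxybenzaldehyde and 3,4,5-trihydroxybenzaldehyde.
5. Ring order: rings B–G are bought as arenes; ring A is the only ring formed (step 13), before any coupling.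

## Route

Step 1
Reactants: 1 4-bromo-2,6-difluorobenzaldehyde
Product: 2 4-bromo-2,6-bis(benzyloxy)benzaldehyde
Conditions: BnOH (2.2 eq), NaH (2.2 eq), THF, 0 °C → rt
Reagents that add atoms: benzyl alcohol, OCc1ccccc1
Why: Twofold SNAr in which both fluorides ortho to the formyl group are displaced by benzyloxide, while the para bromide (a much poorer SNAr leaving group) is kept for the later copper couplings.

Step 2
Reactants: 3 2,3,4-trihydroxybenzaldehyde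
Product: 4 2,3,4-tris(benzyloxy)benzaldehyde
Conditions: BnBr (3.5 eq), K2CO3, KI (cat.), DMF, 70 °C
Reagents that add atoms: benzyl bromide, BrCc1ccccc1
Why: Exhaustive Williamson etherification; warming overcomes the hydrogen bond of the 2-OH to the aldehyde.

Step 3
Reactants: 4 2,3,4-tris(benzyloxy)benzaldehyde
Product: 6 2,3,4-tris(benzyloxy)phenol, via aryl formate 5 (not isolated)
Conditions: mCPBA (1.3 eq), CH2Cl2, 0 °C → rt; then K2CO3 (cat.), MeOH, rt
Reagents that add atoms: mCPBA, OOC(=O)c1cccc(Cl)c1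
Why: Baeyer–Villiger (Dakin-type) oxidation in which the electron-rich o,p-alkoxyaryl group migrates, followed by methanolysis of the formate.

Step 4
Reactants: 6 2,3,4-tris(benzyloxy)phenol
Product: 7 2,3,4-tris(benzyloxy)-6-iodophenol
Conditions: I2 (1.05 eq), NaHCO3, THF/H2O, 0 °C → rt
Reagents that add atoms: iodine, II
Why: Electrophilic aromatic iodination directed by the phenol(ate); para is blocked, so iodine enters the only ortho position (C-6).

Step 5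
Reactants: 7 2,3,4-tris(benzyloxy)-6-iodophenol
Product: 8 2-(allyloxy)-3,4,5-tris(benzyloxy)-1-iodobenzene
Conditions: allyl bromide (1.5 eq), K2CO3, DMF, 50 °C
Reagents that add atoms: allyl bromide, C=CCBr
Why: Williamson etherification masks the hindered phenol as an allyl ether that survives Ullmann conditions and is later removed by Pd(0) without touching benzyl ethers.

Step 6
Reactants: 9 3,4,5-trihydroxybenzaldehyde
Product: 10 4-(allyloxy)-3,5-dihydroxybenzaldehyde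
Conditions: allyl bromide (1.0 eq), NaHCO3 (1.2 eq), NaI (cat.), DMF, 40 °C
Reagents that add atoms: allyl bromide, C=CCBr
Why: Regioselective Williamson alkylation, since bicarbonate ionises only the 4-OH (para to CHO, the most acidic).

Step 7
Reactants: 10 4-(allyloxy)-3,5-dihydroxybenzaldehyde
Product: 11 4-(allyloxy)-3,5-bis(benzyloxy)benzaldehyde
Conditions: BnBr (2.4 eq), K2CO3, DMF, 60 °C
Reagents that add atoms: benzyl bromide, BrCc1ccccc1
Why: Williamson etherification of the two remaining phenols.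

Step 8
Reactants: 11 4-(allyloxy)-3,5-bis(benzyloxy)benzaldehyde
Product: 13 4-(allyloxy)-3,5-bis(benzyloxy)phenol, via aryl formate 12 (not isolated)
Conditions: 30% H2O2 (1.5 eq), H2SO4 (cat.), MeOH, rt
Reagents that add atoms: hydrogen peroxide, OO
Why: Acid-catalysed Dakin oxidation (migration of the p-alkoxyaryl group, formate methanolysed in situ); no peracid is used, so the allyl C=C is not epoxidised.

Step 9
Reactants: 13 4-(allyloxy)-3,5-bis(benzyloxy)phenol; 14 dimethyl 2-chloromalonate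
Product: 15 dimethyl 2-[4-(allyloxy)-3,5-bis(benzyloxy)phenoxy]malonate
Conditions: K2CO3, acetone, reflux
Reagents that add atoms: none
Why: SN2 O-alkylation (Williamson) of the unhindered phenoxide by the α-halomalonate; this creates the future A–O–B oxygen bridge without any aryl–O coupling.

Step 10
Reactants: 15 dimethyl 2-[4-(allyloxy)-3,5-bis(benzyloxy)phenoxy]malonate
Product: 16 rac-2-[4-(allyloxy)-3,5-bis(benzyloxy)phenoxy]-3-methoxy-3-oxopropanoic acid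
Conditions: KOH (1.05 eq), THF/H2O, 0 °C; then 1 M HCl
Reagents that add atoms: potassium hydroxide, [K+].[OH-]
Why: Selective monosaponification of a symmetric malonate (the monocarboxylate resists a second hydroxide attack); the new stereocentre is racemic and is destroyed later.

Step 11
Reactants: 17 dimethyl 3-oxopentanedioate (2 eq)
Product: 18 magnesium bis(1,5-dimethoxy-1,5-dioxopent-2-en-3-olate)
Conditions: Mg(OMe)2 (1 eq), MeOH, rt; evaporate, dry in vacuo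
Reagents that add atoms: magnesium methoxide, C[O-].C[O-].[Mg+2]
Why: Acid–base formation of the stable magnesium β-keto ester chelate, which protects the ketone from self-aldol reaction and directs acylation to carbon.

Step 12
Reactants: 16 rac-2-[4-(allyloxy)-3,5-bis(benzyloxy)phenoxy]-3-methoxy-3-oxopropanoic acid; 18 magnesium bis(1,5-dimethoxy-1,5-dioxopent-2-en-3-olate)
Product: 20 dimethyl 2-{2-[4-(allyloxy)-3,5-bis(benzyloxy)phenoxy]-3-methoxy-3-oxopropanoyl}-3-oxopentanedioate, via acid chloride 19 (not isolated)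
Conditions: (COCl)2 (1.2 eq), DMF (cat.), CH2Cl2, 0 °C → rt, evaporate; then 18 (1.1 eq), CH2Cl2, 0 °C → rt; 1 M HCl work-up
Reagents that add atoms: none
Why: Intermolecular crossed Claisen condensation (acyl chloride / magnesium β-keto ester enolate variant) forms the C–C bond that joins the two fragments, with Mg chelation enforcing C- over O-acylation; the new sp3 centres form unselectively and are erased on aromatisation.

Step 13
Reactants: 20 dimethyl 2-{2-[4-(allyloxy)-3,5-bis(benzyloxy)phenoxy]-3-methoxy-3-oxopropanoyl}-3-oxopentanedioate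
Product: 21 dimethyl 5-[4-(allyloxy)-3,5-bis(benzyloxy)phenoxy]-2,4,6-trihydroxybenzene-1,3-dicarboxylate
Conditions: Mg(OMe)2 (3 eq), MeOH, reflux, Ar; then 1 M HCl, 0 °C
Reagents that add atoms: none
Why: Magnesium-templated Dieckmann (intramolecular Claisen) condensation of the C-4 methylene onto the aryloxymalonyl ester closes ring A, which tautomerises irreversibly to the phloroglucinol while pyranone by-products can reopen under methoxide.

Step 14
Reactants: 21 dimethyl 5-[4-(allyloxy)-3,5-bis(benzyloxy)phenoxy]-2,4,6-trihydroxybenzene-1,3-dicarboxylate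
Product: 24 2-[4-(allyloxy)-3,5-bis(benzyloxy)phenoxy]benzene-1,3,5-triyl triacetate, via dicarboxylic acid 22 (not isolated), via triol 23 (not isolated)
Conditions: KOH (10 eq), degassed H2O/EtOH, reflux, Ar; HCl to pH 2, 70 °C; extract; then Ac2O, pyridine, rt
Reagents that add atoms: acetic anhydride, CC(=O)OC(C)=O
Why: Saponification followed by the facile double decarboxylation of 2,4,6-trihydroxybenzoic acids (through their keto tautomers); the air-sensitive triol is trapped at once by O-acetylation.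

Step 15
Reactants: 24 2-[4-(allyloxy)-3,5-bis(benzyloxy)phenoxy]benzene-1,3,5-triyl triacetate
Product: 25 2-(allyloxy)-1,3-bis(benzyloxy)-5-[2,4,6-tris(benzyloxy)phenoxy]benzene
Conditions: BnCl (3.6 eq), NaH (7 eq), DMF, 0 °C; H2O (3.3 eq) added slowly; → rt
Reagents that add atoms: benzyl chloride, ClCc1ccccc1
Why: In-situ deacetylation and Williamson O-benzylation, in which each phenoxide is benzylated as it is released, which suppresses the C-benzylation typical of free phloroglucinols.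

Step 16
Reactants: 25 2-(allyloxy)-1,3-bis(benzyloxy)-5-[2,4,6-tris(benzyloxy)phenoxy]benzene
Product: 26 2,6-bis(benzyloxy)-4-[2,4,6-tris(benzyloxy)phenoxy]phenol
Conditions: Pd(PPh3)4 (5 mol%), morpholine (5 eq), THF, rt, Ar
Reagents that add atoms: none
Why: Tsuji–Trost deallylation (π-allylpalladium trapped by morpholine) frees the hindered B-ring phenol and leaves benzyl ethers untouched.

Step 17
Reactants: 26 2,6-bis(benzyloxy)-4-[2,4,6-tris(benzyloxy)phenoxy]phenol; 8 2-(allyloxy)-3,4,5-tris(benzyloxy)-1-iodobenzene (1.3 eq)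
Product: 27 trimer allyl ether A–O–B–O–C(OAll)
Conditions: CuI (20 mol%), picolinic acid (40 mol%), K3PO4 (2 eq), DMSO, 90 °C, Ar
Reagents that add atoms: none
Why: Ullmann-type Cu-catalysed C–O coupling under picolinic acid conditions, which tolerate ortho-substituted partners, forms the tri-ortho-substituted B–O–C ether at the carbon that carried iodine.

Step 18
Reactants: 27 trimer allyl ether A–O–B–O–C(OAll)
Product: 28 trimer phenol A–O–B–O–C(OH)
Conditions: Pd(PPh3)4 (5 mol%), morpholine (5 eq), THF, rt, Ar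
Reagents that add atoms: none
Why: Tsuji–Trost deallylation as in step 16.

Step 19
Reactants: 28 trimer phenol A–O–B–O–C(OH); 2 4-bromo-2,6-bis(benzyloxy)benzaldehyde (1.3 eq)
Product: 29 tetramer aldehyde A–O–B–O–C–O–D(CHO)
Conditions: CuI (10 mol%), picolinic acid (20 mol%), K3PO4 (2 eq), DMSO, 85 °C, Ar
Reagents that add atoms: none
Why: Ullmann-type C–O coupling of the hindered phenol with an unhindered aryl bromide that is activated by its para-formyl group.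

Step 20
Reactants: 29 tetramer aldehyde A–O–B–O–C–O–D(CHO)
Product: 31 tetramer phenol A–O–B–O–C–O–D(OH), via aryl formate 30 (not isolated)
Conditions: mCPBA (1.3 eq), CH2Cl2, 0 °C → rt; then K2CO3 (cat.), MeOH/THF, rt
Reagents that add atoms: mCPBA, OOC(=O)c1cccc(Cl)c1
Why: Baeyer–Villiger (Dakin-type) oxidation of the 2,6-dialkoxy-4-aryloxybenzaldehyde with aryl migration, then formate methanolysis, gives the hindered D-ring phenol.

Step 21
Reactants: 31 tetramer phenol A–O–B–O–C–O–D(OH); 8 2-(allyloxy)-3,4,5-tris(benzyloxy)-1-iodobenzene (1.3 eq)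
Product: 32 pentamer allyl ether A–O–B–O–C–O–D–O–E(OAll)
Conditions: CuI (20 mol%), picolinic acid (40 mol%), K3PO4 (2 eq), DMSO, 90 °C, Ar
Reagents that add atoms: none
Why: Ullmann-type C–O coupling as in step 17 forms the second tri-ortho-substituted ether (D–O–E).

Step 22
Reactants: 32 pentamer allyl ether A–O–B–O–C–O–D–O–E(OAll)
Product: 33 pentamer phenol A–O–B–O–C–O–D–O–E(OH)
Conditions: Pd(PPh3)4 (5 mol%), morpholine (5 eq), THF, rt, Ar
Reagents that add atoms: none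
Why: Tsuji–Trost deallylation as in step 16.

Step 23
Reactants: 33 pentamer phenol A–O–B–O–C–O–D–O–E(OH); 2 4-bromo-2,6-bis(benzyloxy)benzaldehyde (1.3 eq)
Product: 34 hexamer aldehyde A–O–B–O–C–O–D–O–E–O–F(CHO)
Conditions: CuI (10 mol%), picolinic acid (20 mol%), K3PO4 (2 eq), DMSO, 85 °C, Ar
Reagents that add atoms: none
Why: Ullmann-type C–O coupling as in step 19.

Step 24
Reactants: 34 hexamer aldehyde A–O–B–O–C–O–D–O–E–O–F(CHO)
Product: 36 hexamer phenol A–O–B–O–C–O–D–O–E–O–F(OH), via aryl formate 35 (not isolated)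
Conditions: mCPBA (1.3 eq), CH2Cl2, 0 °C → rt; then K2CO3 (cat.), MeOH/THF, rt
Reagents that add atoms: mCPBA, OOC(=O)c1cccc(Cl)c1
Why: Baeyer–Villiger (Dakin-type) oxidation and formate methanolysis as in step 20.

Step 25
Reactants: 36 hexamer phenol A–O–B–O–C–O–D–O–E–O–F(OH); 2 4-bromo-2,6-bis(benzyloxy)benzaldehyde (1.5 eq)
Product: 37 heptamer aldehyde A–O–B–O–C–O–D–O–E–O–F–O–G(CHO)
Conditions: CuI (10 mol%), picolinic acid (20 mol%), K3PO4 (2 eq), DMSO, 85 °C, Ar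
Reagents that add atoms: none
Why: Ullmann-type C–O coupling of the hindered F-ring phenol with the activated, unhindered bromide brings in ring G with its 4-oxygen still masked as CHO.

Step 26
Reactants: 37 heptamer aldehyde A–O–B–O–C–O–D–O–E–O–F–O–G(CHO)
Product: 39 heptamer phenol A–O–B–O–C–O–D–O–E–O–F–O–G(OH), via aryl formate 38 (not isolated)
Conditions: mCPBA (1.3 eq), CH2Cl2, 0 °C → rt; then K2CO3 (cat.), MeOH/THF, rt
Reagents that add atoms: mCPBA, OOC(=O)c1cccc(Cl)c1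
Why: Baeyer–Villiger (Dakin-type) oxidation turns the last formyl group into the 4-OH of ring G.

Step 27
Reactants: 39 heptamer phenol A–O–B–O–C–O–D–O–E–O–F–O–G(OH)
Product: 40 target CNP0292517.0
Conditions: H2 (3 bar), 20% Pd(OH)2/C, THF/MeOH (1:1), rt; filter and concentrate under Ar
Reagents that add atoms: none
Why: Catalytic hydrogenolysis cleaves all 17 benzyl ethers while the diaryl ether bonds and arenes are inert; the product is achiral, so no stereochemistry is at stake.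

## Compound list

1 | 4-bromo-2,6-difluorobenzaldehyde | O=Cc1c(F)cc(Br)cc1F | starting material
2 | 4-bromo-2,6-bis(benzyloxy)benzaldehyde | O=Cc1c(OCc2ccccc2)cc(Br)cc1OCc1ccccc1 | intermediate
3 | 2,3,4-trihydroxybenzaldehyde | O=Cc1ccc(O)c(O)c1O | starting material
4 | 2,3,4-tris(benzyloxy)benzaldehyde | O=Cc1ccc(OCc2ccccc2)c(OCc2ccccc2)c1OCc1ccccc1 | intermediate
5 | 2,3,4-tris(benzyloxy)phenyl formate | O=COc1ccc(OCc2ccccc2)c(OCc2ccccc2)c1OCc1ccccc1 | intermediate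
6 | 2,3,4-tris(benzyloxy)phenol | Oc1ccc(OCc2ccccc2)c(OCc2ccccc2)c1OCc1ccccc1 | intermediate
7 | 2,3,4-tris(benzyloxy)-6-iodophenol | Oc1c(I)cc(OCc2ccccc2)c(OCc2ccccc2)c1OCc1ccccc1 | intermediate
8 | 2-(allyloxy)-3,4,5-tris(benzyloxy)-1-iodobenzene | C=CCOc1c(I)cc(OCc2ccccc2)c(OCc2ccccc2)c1OCc1ccccc1 | intermediate
9 | 3,4,5-trihydroxybenzaldehyde | O=Cc1cc(O)c(O)c(O)c1 | starting material
10 | 4-(allyloxy)-3,5-dihydroxybenzaldehyde | O=Cc1cc(O)c(OCC=C)c(O)c1 | intermediate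
11 | 4-(allyloxy)-3,5-bis(benzyloxy)benzaldehyde | O=Cc1cc(OCc2ccccc2)c(OCC=C)c(OCc2ccccc2)c1 | intermediate
12 | 4-(allyloxy)-3,5-bis(benzyloxy)phenyl formate | O=COc1cc(OCc2ccccc2)c(OCC=C)c(OCc2ccccc2)c1 | intermediate
13 | 4-(allyloxy)-3,5-bis(benzyloxy)phenol | Oc1cc(OCc2ccccc2)c(OCC=C)c(OCc2ccccc2)c1 | intermediate
14 | dimethyl 2-chloromalonate | COC(=O)C(Cl)C(=O)OC | starting material
15 | dimethyl 2-[4-(allyloxy)-3,5-bis(benzyloxy)phenoxy]malonate | COC(=O)C(Oc1cc(OCc2ccccc2)c(OCC=C)c(OCc2ccccc2)c1)C(=O)OC | intermediate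
16 | rac-2-[4-(allyloxy)-3,5-bis(benzyloxy)phenoxy]-3-methoxy-3-oxopropanoic acid | COC(=O)C(Oc1cc(OCc2ccccc2)c(OCC=C)c(OCc2ccccc2)c1)C(O)=O | intermediate
17 | dimethyl 3-oxopentanedioate (dimethyl 3-oxoglutarate) | COC(=O)CC(=O)CC(=O)OC | starting material
18 | magnesium bis(1,5-dimethoxy-1,5-dioxopent-2-en-3-olate) | [Mg+2].COC(=O)CC([O-])=CC(=O)OC.COC(=O)CC([O-])=CC(=O)OC | intermediate
19 | rac-methyl 2-[4-(allyloxy)-3,5-bis(benzyloxy)phenoxy]-3-chloro-3-oxopropanoate | COC(=O)C(Oc1cc(OCc2ccccc2)c(OCC=C)c(OCc2ccccc2)c1)C(Cl)=O | intermediate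
20 | dimethyl 2-{2-[4-(allyloxy)-3,5-bis(benzyloxy)phenoxy]-3-methoxy-3-oxopropanoyl}-3-oxopentanedioate (stereoisomer/enol mixture) | COC(=O)CC(=O)C(C(=O)OC)C(=O)C(Oc1cc(OCc2ccccc2)c(OCC=C)c(OCc2ccccc2)c1)C(=O)OC | intermediate
21 | dimethyl 5-[4-(allyloxy)-3,5-bis(benzyloxy)phenoxy]-2,4,6-trihydroxybenzene-1,3-dicarboxylate | COC(=O)c1c(O)c(C(=O)OC)c(O)c(Oc2cc(OCc3ccccc3)c(OCC=C)c(OCc3ccccc3)c2)c1O | intermediate
22 | 5-[4-(allyloxy)-3,5-bis(benzyloxy)phenoxy]-2,4,6-trihydroxybenzene-1,3-dicarboxylic acid | OC(=O)c1c(O)c(C(=O)O)c(O)c(Oc2cc(OCc3ccccc3)c(OCC=C)c(OCc3ccccc3)c2)c1O | intermediate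
23 | 2-[4-(allyloxy)-3,5-bis(benzyloxy)phenoxy]benzene-1,3,5-triol | Oc1cc(O)c(Oc2cc(OCc3ccccc3)c(OCC=C)c(OCc3ccccc3)c2)c(O)c1 | intermediate
24 | 2-[4-(allyloxy)-3,5-bis(benzyloxy)phenoxy]benzene-1,3,5-triyl triacetate | CC(=O)Oc1cc(OC(C)=O)c(Oc2cc(OCc3ccccc3)c(OCC=C)c(OCc3ccccc3)c2)c(OC(C)=O)c1 | intermediate
25 | 2-(allyloxy)-1,3-bis(benzyloxy)-5-[2,4,6-tris(benzyloxy)phenoxy]benzene, A–O–B(OAll) | c1(OCc2ccccc2)cc(OCc2ccccc2)c(c(OCc2ccccc2)c1)Oc1cc(OCc2ccccc2)c(OCC=C)c(OCc2ccccc2)c1 | intermediate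
26 | 2,6-bis(benzyloxy)-4-[2,4,6-tris(benzyloxy)phenoxy]phenol, A–O–B(OH) | c1(OCc2ccccc2)cc(OCc2ccccc2)c(c(OCc2ccccc2)c1)Oc1cc(OCc2ccccc2)c(O)c(OCc2ccccc2)c1 | intermediate
27 | trimer allyl ether A–O–B–O–C(OAll): 1-(allyloxy)-2,3,4-tris(benzyloxy)-6-{2,6-bis(benzyloxy)-4-[2,4,6-tris(benzyloxy)phenoxy]phenoxy}benzene | c1(OCc2ccccc2)cc(OCc2ccccc2)c(c(OCc2ccccc2)c1)Oc1cc(OCc2ccccc2)c(c(OCc2ccccc2)c1)Oc1cc(OCc2ccccc2)c(OCc2ccccc2)c(OCc2ccccc2)c1OCC=C | intermediate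
28 | trimer phenol A–O–B–O–C(OH) | c1(OCc2ccccc2)cc(OCc2ccccc2)c(c(OCc2ccccc2)c1)Oc1cc(OCc2ccccc2)c(c(OCc2ccccc2)c1)Oc1cc(OCc2ccccc2)c(OCc2ccccc2)c(OCc2ccccc2)c1O | intermediate
29 | tetramer aldehyde A–O–B–O–C–O–D(CHO) | c1(OCc2ccccc2)cc(OCc2ccccc2)c(c(OCc2ccccc2)c1)Oc1cc(OCc2ccccc2)c(c(OCc2ccccc2)c1)Oc1cc(OCc2ccccc2)c(OCc2ccccc2)c(OCc2ccccc2)c1Oc1cc(OCc2ccccc2)c(C=O)c(OCc2ccccc2)c1 | intermediate
30 | tetramer formate A–O–B–O–C–O–D(OCHO) | c1(OCc2ccccc2)cc(OCc2ccccc2)c(c(OCc2ccccc2)c1)Oc1cc(OCc2ccccc2)c(c(OCc2ccccc2)c1)Oc1cc(OCc2ccccc2)c(OCc2ccccc2)c(OCc2ccccc2)c1Oc1cc(OCc2ccccc2)c(OC=O)c(OCc2ccccc2)c1 | intermediate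
31 | tetramer phenol A–O–B–O–C–O–D(OH) | c1(OCc2ccccc2)cc(OCc2ccccc2)c(c(OCc2ccccc2)c1)Oc1cc(OCc2ccccc2)c(c(OCc2ccccc2)c1)Oc1cc(OCc2ccccc2)c(OCc2ccccc2)c(OCc2ccccc2)c1Oc1cc(OCc2ccccc2)c(O)c(OCc2ccccc2)c1 | intermediate
32 | pentamer allyl ether A–O–B–O–C–O–D–O–E(OAll) | c1(OCc2ccccc2)cc(OCc2ccccc2)c(c(OCc2ccccc2)c1)Oc1cc(OCc2ccccc2)c(c(OCc2ccccc2)c1)Oc1cc(OCc2ccccc2)c(OCc2ccccc2)c(OCc2ccccc2)c1Oc1cc(OCc2ccccc2)c(c(OCc2ccccc2)c1)Oc1cc(OCc2ccccc2)c(OCc2ccccc2)c(OCc2ccccc2)c1OCC=C | intermediate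
33 | pentamer phenol A–O–B–O–C–O–D–O–E(OH) | c1(OCc2ccccc2)cc(OCc2ccccc2)c(c(OCc2ccccc2)c1)Oc1cc(OCc2ccccc2)c(c(OCc2ccccc2)c1)Oc1cc(OCc2ccccc2)c(OCc2ccccc2)c(OCc2ccccc2)c1Oc1cc(OCc2ccccc2)c(c(OCc2ccccc2)c1)Oc1cc(OCc2ccccc2)c(OCc2ccccc2)c(OCc2ccccc2)c1O | intermediate
34 | hexamer aldehyde A–O–B–O–C–O–D–O–E–O–F(CHO) | c1(OCc2ccccc2)cc(OCc2ccccc2)c(c(OCc2ccccc2)c1)Oc1cc(OCc2ccccc2)c(c(OCc2ccccc2)c1)Oc1cc(OCc2ccccc2)c(OCc2ccccc2)c(OCc2ccccc2)c1Oc1cc(OCc2ccccc2)c(c(OCc2ccccc2)c1)Oc1cc(OCc2ccccc2)c(OCc2ccccc2)c(OCc2ccccc2)c1Oc1cc(OCc2ccccc2)c(C=O)c(OCc2ccccc2)c1 | intermediate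
35 | hexamer formate A–O–B–O–C–O–D–O–E–O–F(OCHO) | c1(OCc2ccccc2)cc(OCc2ccccc2)c(c(OCc2ccccc2)c1)Oc1cc(OCc2ccccc2)c(c(OCc2ccccc2)c1)Oc1cc(OCc2ccccc2)c(OCc2ccccc2)c(OCc2ccccc2)c1Oc1cc(OCc2ccccc2)c(c(OCc2ccccc2)c1)Oc1cc(OCc2ccccc2)c(OCc2ccccc2)c(OCc2ccccc2)c1Oc1cc(OCc2ccccc2)c(OC=O)c(OCc2ccccc2)c1 | intermediate
36 | hexamer phenol A–O–B–O–C–O–D–O–E–O–F(OH) | c1(OCc2ccccc2)cc(OCc2ccccc2)c(c(OCc2ccccc2)c1)Oc1cc(OCc2ccccc2)c(c(OCc2ccccc2)c1)Oc1cc(OCc2ccccc2)c(OCc2ccccc2)c(OCc2ccccc2)c1Oc1cc(OCc2ccccc2)c(c(OCc2ccccc2)c1)Oc1cc(OCc2ccccc2)c(OCc2ccccc2)c(OCc2ccccc2)c1Oc1cc(OCc2ccccc2)c(O)c(OCc2ccccc2)c1 | intermediate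
37 | heptamer aldehyde A–O–B–O–C–O–D–O–E–O–F–O–G(CHO) | c1(OCc2ccccc2)cc(OCc2ccccc2)c(c(OCc2ccccc2)c1)Oc1cc(OCc2ccccc2)c(c(OCc2ccccc2)c1)Oc1cc(OCc2ccccc2)c(OCc2ccccc2)c(OCc2ccccc2)c1Oc1cc(OCc2ccccc2)c(c(OCc2ccccc2)c1)Oc1cc(OCc2ccccc2)c(OCc2ccccc2)c(OCc2ccccc2)c1Oc1cc(OCc2ccccc2)c(c(OCc2ccccc2)c1)Oc1cc(OCc2ccccc2)c(C=O)c(OCc2ccccc2)c1 | intermediate
38 | heptamer formate A–O–B–O–C–O–D–O–E–O–F–O–G(OCHO) | c1(OCc2ccccc2)cc(OCc2ccccc2)c(c(OCc2ccccc2)c1)Oc1cc(OCc2ccccc2)c(c(OCc2ccccc2)c1)Oc1cc(OCc2ccccc2)c(OCc2ccccc2)c(OCc2ccccc2)c1Oc1cc(OCc2ccccc2)c(c(OCc2ccccc2)c1)Oc1cc(OCc2ccccc2)c(OCc2ccccc2)c(OCc2ccccc2)c1Oc1cc(OCc2ccccc2)c(c(OCc2ccccc2)c1)Oc1cc(OCc2ccccc2)c(OC=O)c(OCc2ccccc2)c1 | intermediate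
39 | heptamer phenol A–O–B–O–C–O–D–O–E–O–F–O–G(OH), 17 benzyl ethers | c1(OCc2ccccc2)cc(OCc2ccccc2)c(c(OCc2ccccc2)c1)Oc1cc(OCc2ccccc2)c(c(OCc2ccccc2)c1)Oc1cc(OCc2ccccc2)c(OCc2ccccc2)c(OCc2ccccc2)c1Oc1cc(OCc2ccccc2)c(c(OCc2ccccc2)c1)Oc1cc(OCc2ccccc2)c(OCc2ccccc2)c(OCc2ccccc2)c1Oc1cc(OCc2ccccc2)c(c(OCc2ccccc2)c1)Oc1cc(OCc2ccccc2)c(O)c(OCc2ccccc2)c1 | intermediate
40 | CNP0292517.0 (achiral) | Oc1cc(O)c(Oc2cc(O)c(Oc3cc(O)c(O)c(O)c3Oc3cc(O)c(Oc4cc(O)c(O)c(O)c4Oc4cc(O)c(Oc5cc(O)c(O)c(O)c5)c(O)c4)c(O)c3)c(O)c2)c(O)c1 | target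

## Step count and risk

Total steps: 27. Longest linear sequence: 21 steps (9 → 40: steps 6–10 and 12–27).

**Step 13 (with step 12, the ring-A annulation).** The tricarbonyl compound 20 may close through oxygen to 2-pyranones or lose its acyl group by retro-Claisen cleavage instead of closing to the arene. The fallback sets out from 16 and comes back at 24. Acid chloride 19 is made from 16 as in step 12 and added to 1-methoxy-1,3-bis(trimethylsilyloxy)buta-1,3-diene (Chan's diene, COC(O[Si](C)(C)C)=CC(=C)O[Si](C)(C)C) in CH2Cl2 at −78 → 20 °C, followed by dilute HCl. This acylates the γ-carbon of the masked acetoacetate dianion (Mukaiyama-type crossed Claisen) and gives dimethyl 2-[4-(allyloxy)-3,5-bis(benzyloxy)phenoxy]-3,5-dioxoheptanedioate F1, which has no tricarbonyl methine and only one ring-closing carbon that can lead to an arene. Mg(OMe)2 in refluxing MeOH then closes C-6 onto the C-1 ester (Dieckmann) to methyl 3-[4-(allyloxy)-3,5-bis(benzyloxy)phenoxy]-2,4,6-trihydroxybenzoate F2. Under the conditions of step 14 this is saponified to 3-[4-(allyloxy)-3,5-bis(benzyloxy)phenoxy]-2,4,6-trihydroxybenzoic acid F3, which loses CO2 to triol 23 and is acetylated to 24.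

**Step 17 (the same coupling recurs in step 21).** The tri-ortho-substituted, very electron-rich diaryl ether may form slowly under Ullmann conditions, with protodeiodination of 8 competing. The fallback sets out from 8 (partner 26) and comes back at 27; in the same way it takes 31 to 32. Iodine–magnesium exchange on 8 (i-PrMgCl·LiCl, THF, −40 °C), quenching with B(OMe)3 and aqueous NH4Cl work-up give [2-(allyloxy)-3,4,5-tris(benzyloxy)phenyl]boronic acid F4. This is joined to phenol 26 by an oxidative Chan–Evans–Lam coupling (Cu(OAc)2, pyridine, 4 Å MS, CH2Cl2, dry air, rt), which runs at room temperature and needs no aryl halide.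

**Step 27.** The 17-fold hydrogenolysis may stall at partly benzylated, poorly soluble stages, and the free polyphenol oxidises easily during isolation. The fallback sets out from 39 and comes back at 40. All benzyl ethers are cleaved non-reductively with BCl3 and pentamethylbenzene (cation scavenger) in CH2Cl2 at −78 °C. The crude polyphenol is acetylated directly (Ac2O, pyridine) to the octadecaacetate of 40 F5, which is stable and can be chromatographed on silica. HCl-catalysed methanolysis (AcCl cat., MeOH, Ar, rt) and evaporation then return 40.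

## Further compounds

F1 | step 13 | rac-dimethyl 2-[4-(allyloxy)-3,5-bis(benzyloxy)phenoxy]-3,5-dioxoheptanedioate | COC(=O)C(Oc1cc(OCc2ccccc2)c(OCC=C)c(OCc2ccccc2)c1)C(=O)CC(=O)CC(=O)OC
F2 | step 13 | methyl 3-[4-(allyloxy)-3,5-bis(benzyloxy)phenoxy]-2,4,6-trihydroxybenzoate | COC(=O)c1c(O)cc(O)c(Oc2cc(OCc3ccccc3)c(OCC=C)c(OCc3ccccc3)c2)c1O
F3 | step 13 | 3-[4-(allyloxy)-3,5-bis(benzyloxy)phenoxy]-2,4,6-trihydroxybenzoic acid | OC(=O)c1c(O)cc(O)c(Oc2cc(OCc3ccccc3)c(OCC=C)c(OCc3ccccc3)c2)c1O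
F4 | step 17 | [2-(allyloxy)-3,4,5-tris(benzyloxy)phenyl]boronic acid | OB(O)c1cc(OCc2ccccc2)c(OCc2ccccc2)c(OCc2ccccc2)c1OCC=C
F5 | step 27 | octadecaacetate of 40 | c1(OC(C)=O)cc(OC(C)=O)c(c(OC(C)=O)c1)Oc1cc(OC(C)=O)c(c(OC(C)=O)c1)Oc1cc(OC(C)=O)c(OC(C)=O)c(OC(C)=O)c1Oc1cc(OC(C)=O)c(c(OC(C)=O)c1)Oc1cc(OC(C)=O)c(OC(C)=O)c(OC(C)=O)c1Oc1cc(OC(C)=O)c(c(OC(C)=O)c1)Oc1cc(OC(C)=O)c(OC(C)=O)c(OC(C)=O)c1
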